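Numbering and enabling feature: isochromene numbering throughout (C1 = OCH=, O2, C3, C4, C4a, C5, C6 = ketone, C7 = carbinol, C8 = ester-bearing CH, C8a; C9 = ester carbon on C8; ring A = carbocycle, ring B = pyran). C9–C8–C8a–C4a=C5 is a γ,δ-unsaturated acid and C9–C8–C7–C6–C5 closed by one oxygen is a δ-lactone, so ring A is the [3,3] ring-contraction product of a 6-alkenyl lactone.
Retrosynthesis: cut O2–C3 (ring B, back to a C1 aldehyde and the C3≡C4 alkyne), the side-chain ester O–C bond, C8–C8a (ring A, back to the lactone O–C5 bond), then C7–C8 (bromoacetate tethered on O5), C5–C6 (aldol) and C4–C4a (Sonogashira).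
Forward: enynal, aldol, bromoacetate, δ-lactone, ring A by Ireland–Claisen contraction, side-chain ester, C6 ketone, ring B by silver-catalysed 6-endo closure, free acrylic acid.
Stereochemistry: C5 and C6 from a proline-type anti aldol; C7 by 1,3-induction from C5 in a tethered samarium Reformatsky lactonisation; C8 by chirality transfer from C5 in the key step (C5 and C6 are then consumed); side-chain C4 from (S)-2-methylbutan-1-ol, side-chain C2 by lipase resolution followed by Mitsunobu inversion.

Key step: step 10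

Remark on the chemistry: the dibromide of step 3 is racemic (one enantiomer drawn), and the keto aldehyde of step 18 is drawn in its keto form with the inherited C8a configuration although it will equilibrate with its hydroxymethylene enol, which is harmless because C8a becomes sp2 in step 19.
Abbreviations: TBS = tert-butyldimethylsilyl, TES = triethylsilyl, TMS = trimethylsilyl.

Step 1
Reactants: 1 3-(trimethylsilyl)propiolaldehyde; 2 tert-butyl (triphenylphosphoranylidene)acetate
Product: 3 tert-butyl (E)-5-(trimethylsilyl)pent-2-en-4-ynoate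
Conditions: CH2Cl2, 0 °C → rt
Reagents that add atoms: none
Why: Wittig olefination with a stabilised ylide should give the (E)-enoate, while the silyl group keeps the alkyne terminus masked.

Step 2
Reactants: 3 tert-butyl (E)-5-(trimethylsilyl)pent-2-en-4-ynoate
Product: 4 tert-butyl (E)-pent-2-en-4-ynoate
Conditions: Bu4NF (1.05 equiv), AcOH (1.2 equiv), THF, 0 °C
Reagents that add atoms: none
Why: Fluoride-induced protodesilylation of the alkynylsilane, buffered with acetic acid so that no basic species adds to the enynoate.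

Step 3
Reactants: 5 (E)-4,4-dimethoxybut-2-enal
Product: 7 (Z)-2-bromo-4,4-dimethoxybut-2-enal, via 2,3-dibromo-4,4-dimethoxybutanal 6 (not isolated)
Conditions: Br2, CH2Cl2, −78 → 0 °C; then Et3N, 0 °C → rt
Reagents that add atoms: bromine, BrBr
Why: Bromination–dehydrobromination of an enal: bromine adds to the alkene and triethylamine removes the acidic α-hydrogen with loss of the β-bromide, giving the α-bromo enal in which the formyl and acetal carbons stay trans; the acetal meets no protic acid.

Step 4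
Reactants: 7 (Z)-2-bromo-4,4-dimethoxybut-2-enal; 4 tert-butyl (E)-pent-2-en-4-ynoate
Product: 8 tert-butyl (2E,6E)-6-formyl-8,8-dimethoxyocta-2,6-dien-4-ynoate
Conditions: PdCl2(PPh3)2 (3 mol %), CuI (5 mol %), Et3N, THF, 0 °C → rt
Reagents that add atoms: none
Why: Sonogashira coupling: oxidative addition of the electron-poor vinyl bromide to zerovalent palladium and transfer of the copper acetylide give the enyne with retention of alkene geometry (C4–C4a bond), and the tertiary amine does not add to the enal.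

Step 5
Reactants: 9 hydroxyacetone
Product: 10 1-[(tert-butyldimethylsilyl)oxy]propan-2-one
Conditions: TBSCl, imidazole, CH2Cl2, 0 °C → rt
Reagents that add atoms: tert-butyldimethylsilyl chloride (TBSCl), CC(C)(C)[Si](C)(C)Cl
Why: Imidazole-assisted silylation of the primary alcohol.

Step 6
Reactants: 8 tert-butyl (2E,6E)-6-formyl-8,8-dimethoxyocta-2,6-dien-4-ynoate; 10 1-[(tert-butyldimethylsilyl)oxy]propan-2-one
Product: 11 tert-butyl (2E,6E)-6-[(1S,2S)-2-(TBSO)-1-hydroxy-3-oxobutyl]-8,8-dimethoxyocta-2,6-dien-4-ynoate (anti aldol; 5S,6S)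
Conditions: (S)-5-(pyrrolidin-2-yl)-1H-tetrazole (20 mol %), 10 (5 equiv), DMSO, rt
Reagents that add atoms: none
Why: Proline-type enamine aldol addition: the secondary amine forms the enamine on the oxygen-bearing carbon with the silyloxy group trans to nitrogen, and the acidic tetrazole N–H guides the non-enolisable aldehyde through a chair-like hydrogen-bonded transition state, so the (S)-catalyst should give the anti (5S,6S) adduct; only C5 is needed later, because C6 is oxidised in step 17.

Step 7
Reactants: 11 anti aldol (5S,6S); 12 bromoacetyl bromide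
Product: 13 tert-butyl (2E,6E)-6-[(1S,2S)-1-(2-bromoacetoxy)-2-(TBSO)-3-oxobutyl]-8,8-dimethoxyocta-2,6-dien-4-ynoate
Conditions: pyridine (1.5 equiv), CH2Cl2, −40 → 0 °C
Reagents that add atoms: none
Why: O-acylation of the secondary alcohol with an acid bromide, fast enough at low temperature to avoid β-elimination of the aldol; it places C8 and C9 on O5 as a tether.

Step 8
Reactants: 13 C5 bromoacetate
Product: 15 tert-butyl (2E,6E)-6-[(2S,3S,4R)-3-(TBSO)-4-hydroxy-4-methyl-6-oxooxan-2-yl]-8,8-dimethoxyocta-2,6-dien-4-ynoate, via samarium enolate 14 (not isolated)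
Conditions: SmI2 (0.1 M in THF, 2.2 equiv), THF, −78 °C; AcOH, −78 °C
Reagents that add atoms: none
Why: Intramolecular Reformatsky reaction with divalent samarium: SmI2 reduces the C–Br bond much faster than any other group, and the trivalent samarium enolate adds to the methyl ketone (6-exo-trig, C7–C8 bond, lactone ring) through a samarium-bridged bicyclic chair with the alkenyl, silyloxy and methyl groups equatorial and the ketone oxygen axial, so C7 is set by 1,3-induction from C5 with its hydroxyl trans to the alkenyl group (7R).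

Step 9
Reactants: 15 hydroxy lactone
Product: 16 tert-butyl (2E,6E)-6-[(2S,3S,4R)-3-(TBSO)-4-methyl-6-oxo-4-(TESO)oxan-2-yl]-8,8-dimethoxyocta-2,6-dien-4-ynoate
Conditions: TESOTf (1.3 equiv), 2,6-lutidine, CH2Cl2, −78 °C
Reagents that add atoms: triethylsilyl trifluoromethanesulfonate (TESOTf), CC[Si](CC)(CC)OS(=O)(=O)C(F)(F)F
Why: Silyl triflate silylation of the tertiary alcohol; at −78 °C with a small excess the hydroxyl should react before the triflate can activate the dimethyl acetal.

Step 10
Reactants: 16 6-alkenyl δ-lactone (C7 OTES trans to the alkenyl group)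
Product: 19 (1R,2S,5S,6R)-3-[(3E)-5-tert-butoxy-5-oxopent-3-en-1-yn-1-yl]-5-(TBSO)-2-(dimethoxymethyl)-6-methyl-6-(TESO)cyclohex-3-ene-1-carboxylic acid, via silyl ketene acetal 17 (not isolated), via trimethylsilyl ester 18 (not isolated)
Conditions: TMSCl (4 equiv), KN(SiMe3)2 (1.5 equiv, added last), THF–PhMe, −78 °C → rt, then 80 °C; aq. citric acid, THF, 0 °C
Reagents that add atoms: none
Why: KN(SiMe3)2 removes a C8 proton of 16 with TMSCl already present, so the lactone enolate is O-silylated at once to the cyclic silyl ketene acetal 17, whose C8=C9–O–C5–C4a=C8a array undergoes a concerted [3,3] shift on warming, forming C8–C8a, breaking O–C5 and moving the alkene to C4a=C5. The closest known reaction is the Ireland–Claisen rearrangement in its ring-contracting form, in which 6-alkenyl six-membered lactones give cyclohexenecarboxylic acids. Ring A closes by the sigmatropic shift itself, through a boat-like, bicyclo[2.2.2]octane-shaped transition state enforced by the two-atom C6–C7 bridge between C8 and C5 (a suprafacial pericyclic closure, not an exo or endo attack). C8 is controlled by C5: C8a can reach C8 only on the lactone face that carries the alkenyl group, so the carboxyl group ends cis to the C7 silyloxy group and trans to the C7 methyl group, which is 8R. C8a is controlled by the boat geometry together with the E alkene, which place the dimethoxymethyl group cis to the carboxyl group; this centre is removed later. The step needs enolisation without β-elimination of the C7 silyloxy group and complete chirality transfer; the internal TMSCl quench at −78 °C, the ring-fixed ketene acetal geometry and the tether should secure both, and mild aqueous acid frees the acid from silyl ester 18 without epimerising C8.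

Step 11
Reactants: 20 (S)-2-methylbutan-1-ol
Product: 21 (S)-1-bromo-2-methylbutane
Conditions: PPh3, Br2, imidazole, CH2Cl2, 0 °C → rt
Reagents that add atoms: bromine, BrBr
Why: Appel-type bromination (alkoxyphosphonium, SN2 at the primary carbon); the stereocentre is one carbon away and untouched.

Step 12
Reactants: 21 (S)-1-bromo-2-methylbutane; 22 acetaldehyde
Product: 24 (4S)-4-methylhexan-2-ol as a mixture of both C2 epimers, via Grignard reagent 23 (not isolated)
Conditions: Mg, THF, rt; then MeCHO, −78 → 0 °C; 1 M HCl work-up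
Reagents that add atoms: none
Why: Grignard addition to an aldehyde; the carbinol centre forms without control and is sorted in step 13, while C4 is unaffected.

Step 13
Reactants: 24 (4S)-4-methylhexan-2-ol (C2 epimers)
Product: 25 (2R,4S)-4-methylhexan-2-yl acetate
Conditions: Novozym 435 (immobilised lipase B of Candida antarctica), vinyl acetate, hexane, 30 °C, stopped near half conversion
Reagents that add atoms: vinyl acetate, CC(=O)OC=C
Why: Lipase-catalysed transesterification: lipase B acylates the (R)-configured methyl carbinol much faster, so the (2R,4S) epimer should be taken as its acetate and separated from the unreacted (2S,4S) alcohol; the enol ester makes the acylation irreversible.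

Step 14
Reactants: 25 (2R,4S)-4-methylhexan-2-yl acetate
Product: 26 (2R,4S)-4-methylhexan-2-ol
Conditions: K2CO3 (0.2 equiv), MeOH, rt
Reagents that add atoms: none
Why: Base-catalysed methanolysis of the acetate, which touches neither stereocentre.

Step 15
Reactants: 19 ring A carboxylic acid; 26 (2R,4S)-4-methylhexan-2-ol
Product: 27 (2S,4S)-4-methylhexan-2-yl (1R,2S,5S,6R)-3-[(3E)-5-tert-butoxy-5-oxopent-3-en-1-yn-1-yl]-5-(TBSO)-2-(dimethoxymethyl)-6-methyl-6-(TESO)cyclohex-3-ene-1-carboxylate
Conditions: PPh3, DIAD, THF, 0 °C → rt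
Reagents that add atoms: none
Why: Mitsunobu esterification: the carboxylate displaces the alkoxyphosphonium ion by SN2 with inversion at side-chain C2 (2R to 2S), and since the acid is never activated C8 cannot epimerise through a ketene or enol.

Step 16
Reactants: 27 bis-silylated ester
Product: 28 (2S,4S)-4-methylhexan-2-yl (1R,2S,5S,6R)-3-[(3E)-5-tert-butoxy-5-oxopent-3-en-1-yn-1-yl]-2-(dimethoxymethyl)-5,6-dihydroxy-6-methylcyclohex-3-ene-1-carboxylate
Conditions: HF·pyridine, pyridine, THF, 0 °C → rt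
Reagents that add atoms: none
Why: Fluoride cleavage of both silyl ethers under buffered conditions that should spare the acetal, both esters and C8 and that avoid an alkoxide able to lactonise onto the ester.

Step 17
Reactants: 28 diol
Product: 29 (2S,4S)-4-methylhexan-2-yl (1R,2S,6R)-3-[(3E)-5-tert-butoxy-5-oxopent-3-en-1-yn-1-yl]-2-(dimethoxymethyl)-6-hydroxy-6-methyl-5-oxocyclohex-3-ene-1-carboxylate
Conditions: Dess–Martin periodinane (1.5 equiv), pyridine, CH2Cl2, 0 °C → rt
Reagents that add atoms: none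
Why: Dess–Martin oxidation of the secondary allylic alcohol to the C6 enone; the tertiary C7 alcohol cannot be oxidised and the non-basic medium avoids retro-aldol cleavage.

Step 18
Reactants: 29 enone acetal
Product: 30 (2S,4S)-4-methylhexan-2-yl (1R,2S,6R)-3-[(3E)-5-tert-butoxy-5-oxopent-3-en-1-yn-1-yl]-2-formyl-6-hydroxy-6-methyl-5-oxocyclohex-3-ene-1-carboxylate
Conditions: p-TsOH·H2O (0.2 equiv), THF–H2O (5:1), rt
Reagents that add atoms: water, O
Why: Acid-catalysed acetal hydrolysis; C8a becomes the central carbon of a vinylogous 1,3-dicarbonyl unit and loses its configuration by enolisation as intended, while the tert-butyl ester survives dilute acid.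

Step 19
Reactants: 30 keto aldehyde
Product: 31 (2S,4S)-4-methylhexan-2-yl (7R,8R)-3-[(E)-3-tert-butoxy-3-oxoprop-1-en-1-yl]-7-hydroxy-7-methyl-6-oxo-7,8-dihydro-6H-isochromene-8-carboxylate
Conditions: AgOTf (10 mol %), CH2Cl2, rt, dark
Reagents that add atoms: none
Why: Silver-catalysed cycloisomerisation of an alkynyl aldehyde: AgOTf activates the alkyne, the formyl (enol) oxygen attacks C3 in a 6-endo-dig closure of ring B, and loss of the C8a proton with protodemetalation gives the neutral 6H-isochromen-6-one; C7 and C8 are not involved.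

Step 20
Reactants: 31 tert-butyl ester
Product: 32 (2E)-3-[(7R,8R)-7-hydroxy-7-methyl-8-({[(2S,4S)-4-methylhexan-2-yl]oxy}carbonyl)-6-oxo-7,8-dihydro-6H-isochromen-3-yl]prop-2-enoic acid (CNP0114760.1)
Conditions: TFA–CH2Cl2 (1:4), 0 °C → rt
Reagents that add atoms: none
Why: Acidolysis of the tert-butyl ester with loss of 2-methylpropene, which should leave the secondary alkyl ester, the tertiary alcohol and the vinylogous ester of ring B intact.

Compound list
1 | 3-(trimethylsilyl)propiolaldehyde | C[Si](C)(C)C#CC=O | starting material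
2 | tert-butyl (triphenylphosphoranylidene)acetate | CC(C)(C)OC(=O)C=P(c1ccccc1)(c1ccccc1)c1ccccc1 | starting material
3 | tert-butyl (E)-5-(trimethylsilyl)pent-2-en-4-ynoate | C[Si](C)(C)C#C/C=C/C(=O)OC(C)(C)C | intermediate
4 | tert-butyl (E)-pent-2-en-4-ynoate | C#C/C=C/C(=O)OC(C)(C)C | intermediate
5 | (E)-4,4-dimethoxybut-2-enal | COC(OC)/C=C/C=O | starting material
6 | 2,3-dibromo-4,4-dimethoxybutanal (racemic, 2S*,3R*; not isolated) | O=C[C@H](Br)[C@H](Br)C(OC)OC | intermediate
7 | (Z)-2-bromo-4,4-dimethoxybut-2-enal | O=C/C(Br)=C/C(OC)OC | intermediate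
8 | tert-butyl (2E,6E)-6-formyl-8,8-dimethoxyocta-2,6-dien-4-ynoate | O=C/C(C#C/C=C/C(=O)OC(C)(C)C)=C/C(OC)OC | intermediate
9 | hydroxyacetone | CC(=O)CO | starting material
10 | 1-[(tert-butyldimethylsilyl)oxy]propan-2-one | CC(=O)CO[Si](C)(C)C(C)(C)C | intermediate
11 | anti aldol (5S,6S) | CC(=O)[C@@H](O[Si](C)(C)C(C)(C)C)[C@@H](O)/C(C#C/C=C/C(=O)OC(C)(C)C)=C/C(OC)OC | intermediate
12 | bromoacetyl bromide | O=C(Br)CBr | starting material
13 | C5 bromoacetate of 11 | CC(=O)[C@@H](O[Si](C)(C)C(C)(C)C)[C@@H](OC(=O)CBr)/C(C#C/C=C/C(=O)OC(C)(C)C)=C/C(OC)OC | intermediate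
14 | diiodosamarium enolate of 13 (not isolated) | CC(=O)[C@@H](O[Si](C)(C)C(C)(C)C)[C@@H](OC(=C)O[Sm](I)I)/C(C#C/C=C/C(=O)OC(C)(C)C)=C/C(OC)OC | intermediate
15 | hydroxy lactone (C7 OH trans to the alkenyl group) | O=C1C[C@@](C)(O)[C@@H](O[Si](C)(C)C(C)(C)C)[C@@H](O1)/C(C#C/C=C/C(=O)OC(C)(C)C)=C/C(OC)OC | intermediate
16 | 6-alkenyl δ-lactone, C7 OTES (precursor of the key step) | O=C1C[C@@](C)(O[Si](CC)(CC)CC)[C@@H](O[Si](C)(C)C(C)(C)C)[C@@H](O1)/C(C#C/C=C/C(=O)OC(C)(C)C)=C/C(OC)OC | intermediate
17 | cyclic trimethylsilyl ketene acetal of 16 (not isolated) | C[Si](C)(C)OC1=C[C@@](C)(O[Si](CC)(CC)CC)[C@@H](O[Si](C)(C)C(C)(C)C)[C@@H](O1)/C(C#C/C=C/C(=O)OC(C)(C)C)=C/C(OC)OC | intermediate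
18 | trimethylsilyl ester of 19 (not isolated) | C[Si](C)(C)OC(=O)[C@@H]1[C@H](C(OC)OC)C(C#C/C=C/C(=O)OC(C)(C)C)=C[C@H](O[Si](C)(C)C(C)(C)C)[C@]1(C)O[Si](CC)(CC)CC | intermediate
19 | ring A carboxylic acid (product of the key step) | OC(=O)[C@@H]1[C@H](C(OC)OC)C(C#C/C=C/C(=O)OC(C)(C)C)=C[C@H](O[Si](C)(C)C(C)(C)C)[C@]1(C)O[Si](CC)(CC)CC | intermediate
20 | (S)-2-methylbutan-1-ol | CC[C@H](C)CO | starting material
21 | (S)-1-bromo-2-methylbutane | CC[C@H](C)CBr | intermediate
22 | acetaldehyde | CC=O | starting material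
23 | (S)-2-methylbutylmagnesium bromide (not isolated) | CC[C@H](C)C[Mg]Br | intermediate
24 | (4S)-4-methylhexan-2-ol, both C2 epimers | CC[C@H](C)CC(C)O | intermediate
25 | (2R,4S)-4-methylhexan-2-yl acetate | CC[C@H](C)C[C@@H](C)OC(C)=O | intermediate
26 | (2R,4S)-4-methylhexan-2-ol | CC[C@H](C)C[C@@H](C)O | intermediate
27 | (2S,4S)-4-methylhexan-2-yl ester of 19 | CC[C@H](C)C[C@H](C)OC(=O)[C@@H]1[C@H](C(OC)OC)C(C#C/C=C/C(=O)OC(C)(C)C)=C[C@H](O[Si](C)(C)C(C)(C)C)[C@]1(C)O[Si](CC)(CC)CC | intermediate
28 | C6,C7 diol | CC[C@H](C)C[C@H](C)OC(=O)[C@@H]1[C@H](C(OC)OC)C(C#C/C=C/C(=O)OC(C)(C)C)=C[C@H](O)[C@]1(C)O | intermediate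
29 | C6 enone with C1 acetal | CC[C@H](C)C[C@H](C)OC(=O)[C@@H]1[C@H](C(OC)OC)C(C#C/C=C/C(=O)OC(C)(C)C)=CC(=O)[C@]1(C)O | intermediate
30 | C1 aldehyde (keto form) | CC[C@H](C)C[C@H](C)OC(=O)[C@@H]1[C@H](C=O)C(C#C/C=C/C(=O)OC(C)(C)C)=CC(=O)[C@]1(C)O | intermediate
31 | tert-butyl ester of the target | CC[C@H](C)C[C@H](C)OC(=O)[C@@H]1C2=COC(/C=C/C(=O)OC(C)(C)C)=CC2=CC(=O)[C@]1(C)O | intermediate
32 | CNP0114760.1 | CC[C@H](C)C[C@H](C)OC(=O)[C@@H]1C2=COC(/C=C/C(=O)O)=CC2=CC(=O)[C@]1(C)O | target

Total step count: 20.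
Longest linear sequence: 14 steps (1, 2, 4, 6, 7, 8, 9, 10, 15, 16, 17, 18, 19, 20) from 3-(trimethylsilyl)propiolaldehyde.

Steps most likely to fail

Step 10 (key step). What may go wrong: after deprotonation at C8 the enolate may expel the C7 triethylsilyloxy group (E1cB) before it is silylated, or the ketene acetal may decompose on heating before the strained boat is reached. Fallback (known chemistry, the dianion Ireland–Claisen rearrangement of a β-hydroxy ester): it sets out from hydroxy lactone 15, which is left unsilylated. LiN(i-Pr)2 (2.2 equiv, THF, −78 °C) gives the dilithium alkoxide enolate F1, whose β-oxygen is an oxide and cannot leave. TMSCl then gives the bis(trimethylsilyl) ketene acetal F2, which rearranges on warming to the trimethylsilyl ester F3. Aqueous work-up gives the acid with a C7 trimethylsilyl ether F4. Mitsunobu esterification with 26 as in step 15 gives the side-chain ester F5, and HF·pyridine as in step 16 removes both silyl groups, so the route is rejoined at diol 28.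

Step 6. What may go wrong: the hindered silyloxy ketone may form the (E)-enamine slowly, so that conversion, anti/syn ratio and facial selectivity at C5 are poor. Fallback (known chemistry, the primary amino acid catalysed syn aldol of silyl-protected hydroxy ketones through the hydrogen-bonded (Z)-enamine): from 8 and 10, O-tert-butylthreonine (20 mol % of the enantiomer that furnishes the 5S alcohol, NMP, rt) should give the syn aldol (5S,6R) F6, the C6 epimer of 11 with the same C5 configuration. Because C6 only carries the oxygen that becomes the ketone in step 17, the C6-epimeric series is taken through steps 7 to 16 with the same reagents: bromoacetate F7, samarium enolate F8, hydroxy lactone F9, triethylsilyl ether F10, silyl ketene acetal F11, trimethylsilyl ester F12, ring A acid F13, side-chain ester F14 and diol F15. Dess–Martin oxidation of F15 as in step 17 gives enone 29, where the route is rejoined.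

Step 8. What may go wrong: divalent samarium may also cleave the α-silyloxy ketone or reduce the enynoate, or the β-acyloxy ketone may eliminate to an enone. Fallback (known chemistry, intermolecular ester enolate addition under Felkin–Anh control followed by lactonisation): from 11, TESCl and imidazole give the C5 triethylsilyl ether F16. The lithium enolate of methyl acetate F17 (methyl acetate, LiN(i-Pr)2, THF, −78 °C) adds to the methyl ketone anti to the C6 silyloxy group to give the hydroxy ester F18. Pyridinium p-toluenesulfonate in MeOH removes the triethylsilyl group to give the dihydroxy ester F19, which lactonises (same acid, toluene, 50 °C) to hydroxy lactone 15, where the route is rejoined.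

Further compounds
F1 | step 10 | dilithium alkoxide enolate of 15 | [Li]OC1=C[C@@](C)(O[Li])[C@@H](O[Si](C)(C)C(C)(C)C)[C@@H](O1)/C(C#C/C=C/C(=O)OC(C)(C)C)=C/C(OC)OC
F2 | step 10 | bis(trimethylsilyl) ketene acetal (C7 OTMS) | C[Si](C)(C)OC1=C[C@@](C)(O[Si](C)(C)C)[C@@H](O[Si](C)(C)C(C)(C)C)[C@@H](O1)/C(C#C/C=C/C(=O)OC(C)(C)C)=C/C(OC)OC
F3 | step 10 | trimethylsilyl ester of F4 | C[Si](C)(C)OC(=O)[C@@H]1[C@H](C(OC)OC)C(C#C/C=C/C(=O)OC(C)(C)C)=C[C@H](O[Si](C)(C)C(C)(C)C)[C@]1(C)O[Si](C)(C)C
F4 | step 10 | ring A acid with C7 OTMS | OC(=O)[C@@H]1[C@H](C(OC)OC)C(C#C/C=C/C(=O)OC(C)(C)C)=C[C@H](O[Si](C)(C)C(C)(C)C)[C@]1(C)O[Si](C)(C)C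
F5 | step 10 | (2S,4S)-4-methylhexan-2-yl ester of F4 | CC[C@H](C)C[C@H](C)OC(=O)[C@@H]1[C@H](C(OC)OC)C(C#C/C=C/C(=O)OC(C)(C)C)=C[C@H](O[Si](C)(C)C(C)(C)C)[C@]1(C)O[Si](C)(C)C
F6 | step 6 | syn aldol (5S,6R), C6 epimer of 11 | CC(=O)[C@H](O[Si](C)(C)C(C)(C)C)[C@@H](O)/C(C#C/C=C/C(=O)OC(C)(C)C)=C/C(OC)OC
F7 | step 6 | C6 epimer of bromoacetate 13 | CC(=O)[C@H](O[Si](C)(C)C(C)(C)C)[C@@H](OC(=O)CBr)/C(C#C/C=C/C(=O)OC(C)(C)C)=C/C(OC)OC
F8 | step 6 | C6 epimer of samarium enolate 14 | CC(=O)[C@H](O[Si](C)(C)C(C)(C)C)[C@@H](OC(=C)O[Sm](I)I)/C(C#C/C=C/C(=O)OC(C)(C)C)=C/C(OC)OC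
F9 | step 6 | C6 epimer of hydroxy lactone 15 | O=C1C[C@@](C)(O)[C@H](O[Si](C)(C)C(C)(C)C)[C@@H](O1)/C(C#C/C=C/C(=O)OC(C)(C)C)=C/C(OC)OC
F10 | step 6 | C6 epimer of lactone 16 | O=C1C[C@@](C)(O[Si](CC)(CC)CC)[C@H](O[Si](C)(C)C(C)(C)C)[C@@H](O1)/C(C#C/C=C/C(=O)OC(C)(C)C)=C/C(OC)OC
F11 | step 6 | C6 epimer of ketene acetal 17 | C[Si](C)(C)OC1=C[C@@](C)(O[Si](CC)(CC)CC)[C@H](O[Si](C)(C)C(C)(C)C)[C@@H](O1)/C(C#C/C=C/C(=O)OC(C)(C)C)=C/C(OC)OC
F12 | step 6 | C6 epimer of silyl ester 18 | C[Si](C)(C)OC(=O)[C@@H]1[C@H](C(OC)OC)C(C#C/C=C/C(=O)OC(C)(C)C)=C[C@@H](O[Si](C)(C)C(C)(C)C)[C@]1(C)O[Si](CC)(CC)CC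
F13 | step 6 | C6 epimer of acid 19 | OC(=O)[C@@H]1[C@H](C(OC)OC)C(C#C/C=C/C(=O)OC(C)(C)C)=C[C@@H](O[Si](C)(C)C(C)(C)C)[C@]1(C)O[Si](CC)(CC)CC
F14 | step 6 | C6 epimer of ester 27 | CC[C@H](C)C[C@H](C)OC(=O)[C@@H]1[C@H](C(OC)OC)C(C#C/C=C/C(=O)OC(C)(C)C)=C[C@@H](O[Si](C)(C)C(C)(C)C)[C@]1(C)O[Si](CC)(CC)CC
F15 | step 6 | C6 epimer of diol 28 | CC[C@H](C)C[C@H](C)OC(=O)[C@@H]1[C@H](C(OC)OC)C(C#C/C=C/C(=O)OC(C)(C)C)=C[C@@H](O)[C@]1(C)O
F16 | step 8 | C5 triethylsilyl ether of 11 | CC(=O)[C@@H](O[Si](C)(C)C(C)(C)C)[C@@H](O[Si](CC)(CC)CC)/C(C#C/C=C/C(=O)OC(C)(C)C)=C/C(OC)OC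
F17 | step 8 | lithium enolate of methyl acetate | [Li]OC(=C)OC
F18 | step 8 | methyl ester adduct (C5 OTES, C7 OH) | COC(=O)C[C@@](C)(O)[C@@H](O[Si](C)(C)C(C)(C)C)[C@@H](O[Si](CC)(CC)CC)/C(C#C/C=C/C(=O)OC(C)(C)C)=C/C(OC)OC
F19 | step 8 | dihydroxy methyl ester (seco ester of 15) | COC(=O)C[C@@](C)(O)[C@@H](O[Si](C)(C)C(C)(C)C)[C@@H](O)/C(C#C/C=C/C(=O)OC(C)(C)C)=C/C(OC)OC
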